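The disconnection cuts the cis-fused α-methylene-γ-butyrolactone across C2–C3 and C3a–C7a (benzofuranone numbering). This opens the lactone ring (O1–C2–C3–C3a–C7a) and the cyclohexene ring (C3a–C4–C5–C6–C7–C7a) at once and leaves an acyclic (Z)-allene–aldehyde plus CO. A Ru3(CO)12-catalysed hetero-Pauson–Khand cyclocarbonylation, run as the last step, closes both rings in one operation and sets C3a and C7a from the C4 acyloxy stereocentre. Its precursor, an octa-3,6,7-trienal already carrying both isobutyrates, is assembled linearly from (S)-citronellic acid. A chelation-controlled enol triflate and a Negishi coupling fix the tetrasubstituted (Z)-alkene, and a catalytic asymmetric allenylboration sets C4.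

Key step: step 11

Remark: locants C2, C3, C3a, C4, C5, C7a refer to the benzofuranone numbering of target 23 unless a compound name gives its own.

Step 1
Reactants: 1 (S)-citronellic acid; 2 N,O-dimethylhydroxylamine hydrochloride
Product: 3 (3S)-N-methoxy-N,3,7-trimethyloct-6-enamide
Conditions: CDI, CH2Cl2, rt; then 2, rt
Reagents that add atoms: N,O-dimethylhydroxylamine hydrochloride, Cl.CNOC
Why: Acyl imidazolide formation and aminolysis (standard Weinreb amide coupling) should leave the C3 stereocentre and the trisubstituted alkene untouched.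

Step 2
Reactants: 3 (3S)-N-methoxy-N,3,7-trimethyloct-6-enamide; 4 acetyl chloride
Product: 5 (3S)-2-acetyl-N-methoxy-N,3,7-trimethyloct-6-enamide (mixture of C2 epimers)
Conditions: LDA (2.1 equiv), THF, −78 °C; then AcCl, −78 → 0 °C; aq. NH4Cl
Reagents that add atoms: acetyl chloride, CC(=O)Cl
Why: C-acylation of the lithium amide enolate (crossed Claisen-type acylation) should give the β-keto amide, the second equivalent of base absorbing its acidic proton; the uncontrolled C2 centre is irrelevant because it becomes sp2 in step 3.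

Step 3
Reactants: 5 (3S)-2-acetyl-N-methoxy-N,3,7-trimethyloct-6-enamide; 6 trifluoromethanesulfonic anhydride
Product: 7 (2Z)-4-[methoxy(methyl)amino]-3-[(2S)-6-methylhept-5-en-2-yl]-4-oxobut-2-en-2-yl trifluoromethanesulfonate
Conditions: NaH, Et2O, 0 °C; then Tf2O (1.05 equiv), −78 → 0 °C
Reagents that add atoms: trifluoromethanesulfonic anhydride, O=S(=O)(OS(=O)(=O)C(F)(F)F)C(F)(F)F
Why: O-triflation of the sodium chelate, in which both carbonyl oxygens are held on the same side of the enolate, should fix the (Z)-geometry (OTf cis to the amide carbonyl), as in chelation-controlled enol triflate formation from 2-substituted acetoacetyl derivatives; both C2 epimers converge.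

Step 4
Reactants: 7 the (Z)-enol triflate; 8 (1,3-dioxolan-2-ylmethyl)zinc bromide
Product: 9 (2Z)-4-(1,3-dioxolan-2-yl)-N-methoxy-N,3-dimethyl-2-[(2S)-6-methylhept-5-en-2-yl]but-2-enamide
Conditions: Pd(PPh3)4 (5 mol%), THF, 50 °C
Reagents that add atoms: (1,3-dioxolan-2-ylmethyl)zinc bromide, Br[Zn]CC1OCCO1
Why: Negishi coupling of the activated β-triflyloxy enamide at zerovalent palladium proceeds with retention of alkene geometry, so the acetal-bearing CH2 should end up cis to the amide carbon.

Step 5
Reactants: 9 the (Z)-enamide acetal; 10 sodium periodate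
Product: 12 (2Z)-4-(1,3-dioxolan-2-yl)-N-methoxy-N,3-dimethyl-2-[(2S)-5-oxopentan-2-yl]but-2-enamide, via vicinal diol 11 (not isolated)
Conditions: OsO4 (2 mol%), NaIO4 (4 equiv), 2,6-lutidine, 1,4-dioxane/H2O 3:1, rt
Reagents that add atoms: osmium tetroxide, O=[Os](=O)(=O)=O (catalytic oxygen-transfer agent); sodium periodate, [Na+].[O-]I(=O)(=O)=O (stoichiometric oxygen source)
Why: In this Lemieux–Johnson cleavage OsO4 should dihydroxylate the unhindered trisubstituted alkene far faster than the hindered, acyl-bearing tetrasubstituted one, and lutidine buffering keeps the dioxolane intact.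

Step 6
Reactants: 12 the aldehyde Weinreb amide
Product: 13 (2Z)-4-(1,3-dioxolan-2-yl)-2-[(2S)-5-hydroxypentan-2-yl]-3-methylbut-2-enal
Conditions: iBu2AlH (3 equiv), THF, −78 °C; aq. potassium sodium tartrate
Reagents that add atoms: none
Why: iBu2AlH reduces the aliphatic aldehyde to the primary alkoxide and turns the Weinreb amide into a chelated hemiaminal that releases the enal only on work-up (Weinreb reduction), so over-reduction is not expected.

Step 7
Reactants: 13 the (Z)-hydroxy enal; 14 4,4,5,5-tetramethyl-2-[3-(trimethylsilyl)prop-2-yn-1-yl]-1,3,2-dioxaborolane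
Product: 16 (4R,5Z)-7-(1,3-dioxolan-2-yl)-5-[(2S)-5-hydroxypentan-2-yl]-6-methyl-3-(trimethylsilyl)hepta-1,2,5-trien-4-ol, via O-pinacolboryl ether 15 (not isolated)
Conditions: (S)-TRIP phosphoric acid (10 mol%), 4 Å molecular sieves, toluene, −20 °C → rt; aq. NaHCO3
Reagents that add atoms: 4,4,5,5-tetramethyl-2-[3-(trimethylsilyl)prop-2-yn-1-yl]-1,3,2-dioxaborolane, C[Si](C)(C)C#CCB1OC(C)(C)C(C)(C)O1
Why: Phosphoric-acid-catalysed propargylboration through a closed six-membered chair transition state (SE2' transfer gives the 1-silylallenyl carbinol) should place the new carbinol centre by Si-face attack on the enal, assigned by analogy with the allylboration model in which the (R)-catalyst attacks the Re face; the free primary hydroxyl is tolerated by the boronate.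

Step 8
Reactants: 16 the silylallenyl diol
Product: 17 (4S,5Z)-7-(1,3-dioxolan-2-yl)-5-[(2S)-5-hydroxypentan-2-yl]-6-methylhepta-1,2,5-trien-4-ol
Conditions: Bu4NF (3 equiv), THF, 0 °C → rt
Reagents that add atoms: none
Why: Fluoride-induced protodesilylation of the 1-silylallene, assisted by the neighbouring alkoxide, should leave the carbinol centre untouched (its descriptor changes from R to S only because silicon is lost).

Step 9
Reactants: 17 the allenyl diol; 18 2-methylpropanoyl chloride (isobutyryl chloride)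
Product: 19 (4S,5Z)-7-(1,3-dioxolan-2-yl)-6-methyl-5-[(2S)-5-(2-methylpropanoyloxy)pentan-2-yl]hepta-1,2,5-trien-4-yl 2-methylpropanoate
Conditions: iPrCOCl (3 equiv), pyridine, DMAP (10 mol%), CH2Cl2, 0 °C → rt
Reagents that add atoms: 2-methylpropanoyl chloride, CC(C)C(=O)Cl
Why: DMAP-catalysed acylation should esterify the primary and the hindered secondary hydroxyl in one operation with retention at the carbinol carbon, installing both esters of the target.

Step 10
Reactants: 19 the diester acetal; 20 water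
Product: 21 (3Z,5S)-3-methyl-4-[(2S)-5-(2-methylpropanoyloxy)pentan-2-yl]-1-oxoocta-3,6,7-trien-5-yl 2-methylpropanoate
Conditions: Et3SiOTf (2 equiv), 2,4,6-collidine (3 equiv), CH2Cl2, 0 °C; then H2O
Reagents that add atoms: water, O
Why: Silyl triflate/collidine acetal cleavage passes through a collidinium intermediate that water hydrolyses to the aldehyde under essentially non-acidic conditions, so the ionisable secondary ester, the allene and the β,γ-position of the new aldehyde should not be disturbed; the aldehyde is used at once.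

Step 11
Reactants: 21 the (Z)-allene–aldehyde; 22 carbon monoxide
Product: 23 (3aR,4S,7aR)-6-methyl-3-methylidene-5-[(2S)-5-(2-methylpropanoyloxy)pentan-2-yl]-2-oxo-2,3,3a,4,7,7a-hexahydro-1-benzofuran-4-yl 2-methylpropanoate
Conditions: Ru3(CO)12 (3 mol%), CO (20 atm), 1,4-dioxane, 120 °C
Reagents that add atoms: carbon monoxide, [C-]#[O+]
Why: A zerovalent ruthenium carbonyl fragment binds the proximal allene π-bond and the aldehyde C=O, oxidative cyclisation forms C3a–C7a and an oxaruthenacycle with the metal on C3, CO inserts into the Ru–C3 bond (C2–C3) and reductive elimination forms C2–O1; this is the known hetero-Pauson–Khand cyclocarbonylation of allenyl aldehydes to α-methylene-γ-butyrolactones. The cyclohexene closes by six-membered C–C coupling across the (Z)-alkene tether inside the bicyclic metallacycle, and the lactone closes as the formal [2+2+1] ring by C–O reductive elimination. C3a and C7a should emerge cis because O1 and C3 sit on the same metal centre when the C3a–C7a bond forms. The C4 stereocentre should control their absolute sense: A(1,2) strain with the C5 side chain holds the isobutyryloxy group pseudoaxial in the half-chair, and the allene adds anti to it because the syn mode would place the metal-bound carbonyl oxygen 1,3-diaxial to the ester, which gives 3aR,7aR. The step needs the proximal over the distal allene π-bond (only the proximal one gives a six-membered ring), the aldehyde over the two ester carbonyls, and no engagement of the hindered tetrasubstituted C5=C6 alkene.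

Compound list
1 | (S)-citronellic acid, (3S)-3,7-dimethyloct-6-enoic acid | OC(=O)C[C@@H](C)CCC=C(C)C | starting material
2 | N,O-dimethylhydroxylamine hydrochloride | Cl.CNOC | starting material
3 | (3S)-N-methoxy-N,3,7-trimethyloct-6-enamide | CON(C)C(=O)C[C@@H](C)CCC=C(C)C | intermediate
4 | acetyl chloride | CC(=O)Cl | starting material
5 | (3S)-2-acetyl-N-methoxy-N,3,7-trimethyloct-6-enamide (C2 epimers) | CON(C)C(=O)C(C(C)=O)[C@@H](C)CCC=C(C)C | intermediate
6 | trifluoromethanesulfonic anhydride | O=S(=O)(OS(=O)(=O)C(F)(F)F)C(F)(F)F | starting material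
7 | (2Z)-4-[methoxy(methyl)amino]-3-[(2S)-6-methylhept-5-en-2-yl]-4-oxobut-2-en-2-yl trifluoromethanesulfonate | CON(C)C(=O)/C([C@@H](C)CCC=C(C)C)=C(/C)OS(=O)(=O)C(F)(F)F | intermediate
8 | (1,3-dioxolan-2-ylmethyl)zinc bromide | Br[Zn]CC1OCCO1 | starting material
9 | (2Z)-4-(1,3-dioxolan-2-yl)-N-methoxy-N,3-dimethyl-2-[(2S)-6-methylhept-5-en-2-yl]but-2-enamide | CON(C)C(=O)/C([C@@H](C)CCC=C(C)C)=C(/C)CC1OCCO1 | intermediate
10 | sodium periodate | [Na+].[O-]I(=O)(=O)=O | starting material
11 | (2Z)-2-[(2S)-5,6-dihydroxy-6-methylheptan-2-yl]-4-(1,3-dioxolan-2-yl)-N-methoxy-N,3-dimethylbut-2-enamide (vicinal diol, epimers at the secondary carbinol) | CON(C)C(=O)/C([C@@H](C)CCC(O)C(C)(C)O)=C(/C)CC1OCCO1 | intermediate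
12 | (2Z)-4-(1,3-dioxolan-2-yl)-N-methoxy-N,3-dimethyl-2-[(2S)-5-oxopentan-2-yl]but-2-enamide | CON(C)C(=O)/C([C@@H](C)CCC=O)=C(/C)CC1OCCO1 | intermediate
13 | (2Z)-4-(1,3-dioxolan-2-yl)-2-[(2S)-5-hydroxypentan-2-yl]-3-methylbut-2-enal | O=C/C([C@@H](C)CCCO)=C(/C)CC1OCCO1 | intermediate
14 | 4,4,5,5-tetramethyl-2-[3-(trimethylsilyl)prop-2-yn-1-yl]-1,3,2-dioxaborolane | C[Si](C)(C)C#CCB1OC(C)(C)C(C)(C)O1 | starting material
15 | O-pinacolboryl ether of 16 at the secondary carbinol | C1COC(O1)C/C(C)=C(/[C@@H](C)CCCO)[C@@H](OB1OC(C)(C)C(C)(C)O1)C(=C=C)[Si](C)(C)C | intermediate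
16 | (4R,5Z)-7-(1,3-dioxolan-2-yl)-5-[(2S)-5-hydroxypentan-2-yl]-6-methyl-3-(trimethylsilyl)hepta-1,2,5-trien-4-ol | C1COC(O1)C/C(C)=C(/[C@@H](C)CCCO)[C@@H](O)C(=C=C)[Si](C)(C)C | intermediate
17 | (4S,5Z)-7-(1,3-dioxolan-2-yl)-5-[(2S)-5-hydroxypentan-2-yl]-6-methylhepta-1,2,5-trien-4-ol | C1COC(O1)C/C(C)=C(/[C@@H](C)CCCO)[C@@H](O)C=C=C | intermediate
18 | 2-methylpropanoyl chloride (isobutyryl chloride) | CC(C)C(=O)Cl | starting material
19 | (4S,5Z)-7-(1,3-dioxolan-2-yl)-6-methyl-5-[(2S)-5-(2-methylpropanoyloxy)pentan-2-yl]hepta-1,2,5-trien-4-yl 2-methylpropanoate | C1COC(O1)C/C(C)=C(/[C@@H](C)CCCOC(=O)C(C)C)[C@@H](OC(=O)C(C)C)C=C=C | intermediate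
20 | water | O | starting material
21 | (3Z,5S)-3-methyl-4-[(2S)-5-(2-methylpropanoyloxy)pentan-2-yl]-1-oxoocta-3,6,7-trien-5-yl 2-methylpropanoate | O=CC/C(C)=C(/[C@@H](C)CCCOC(=O)C(C)C)[C@@H](OC(=O)C(C)C)C=C=C | intermediate
22 | carbon monoxide | [C-]#[O+] | starting material
23 | (3aR,4S,7aR)-6-methyl-3-methylidene-5-[(2S)-5-(2-methylpropanoyloxy)pentan-2-yl]-2-oxo-2,3,3a,4,7,7a-hexahydro-1-benzofuran-4-yl 2-methylpropanoate | C=C1C(=O)O[C@@H]2CC(C)=C([C@@H](C)CCCOC(=O)C(C)C)[C@@H](OC(=O)C(C)C)[C@H]12 | target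

Total step count: 11
Longest linear sequence: 11 steps, from (S)-citronellic acid 1 to 23

Steps most likely to fail

Step 11. At 120 °C on the ruthenium carbonyl the allenylic, allylic isobutyrate may ionise or undergo acyl shift. The β,γ-double bond of the aldehyde may also migrate into conjugation, and facial discrimination by C4 may be incomplete. The fallback sets out from 21 and comes back at 23, forming the two bonds in separate room-temperature operations. Pd-catalysed distannylation–carbocyclisation of the allene–aldehyde (Bu3SnSnBu3, [Pd(C3H5)Cl]2, THF, rt) should give, through intramolecular allylstannane addition, the cis-hydroxy vinylstannane F1. Iododestannylation (I2, CH2Cl2, 0 °C) should give the vinyl iodide F2. Carbonylative lactonisation (Pd(PPh3)4, CO 1 atm, Et3N, MeCN, 60 °C) should then close the α-methylene lactone to 23.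

Step 10. Acetal cleavage may be accompanied by loss or allylic transposition of the doubly activated secondary ester, or by migration of the tetrasubstituted double bond towards the new aldehyde. The fallback sets out from 17 and comes back at 23, moving the esters behind the key step. Silylation (tBuMe2SiOTf, 2,6-lutidine, CH2Cl2, −78 °C) should give the bis-silyl ether F3. The same silyl triflate/collidine acetal cleavage, now without an ionisable ester, should give the bis-silyl allene–aldehyde F4. Cyclocarbonylation (Ru3(CO)12, CO, 1,4-dioxane, 120 °C) should give the bis-silyl lactone F5. HF·pyridine in THF should give the diol lactone F6. Acylation (iPrCOCl, pyridine, DMAP) should give 23.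

Step 7. Addition of the pinacol boronate to the hindered, fully substituted enal may be slow, and facial control by the catalyst may be incomplete. The fallback sets out from 13 and comes back at 17, using reagent-controlled ketone reduction and a Crabbé homologation. LiC≡CSiMe3 (2.5 equiv, THF, −78 °C) should give the carbinol as an epimer mixture F7. MnO2 in CH2Cl2 should oxidise only the doubly activated alcohol to the ynone F8. (R)-2-methyl-CBS-oxazaborolidine with BH3·SMe2 (THF, −30 °C; the silylalkynyl group acts as the small substituent) should give the (R)-carbinol F9. K2CO3 in MeOH should give the terminal alkyne F10. CuI, Cy2NH and paraformaldehyde in refluxing 1,4-dioxane should give 17.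

Further compounds
F1 | step 11 | (1S,5R,6R)-5-hydroxy-3-methyl-2-[(2S)-5-(2-methylpropanoyloxy)pentan-2-yl]-6-[1-(tributylstannyl)ethenyl]cyclohex-2-en-1-yl 2-methylpropanoate | C=C([Sn](CCCC)(CCCC)CCCC)[C@@H]1[C@H](O)CC(C)=C([C@@H](C)CCCOC(=O)C(C)C)[C@H]1OC(=O)C(C)C
F2 | step 11 | (1S,5R,6R)-5-hydroxy-6-(1-iodoethenyl)-3-methyl-2-[(2S)-5-(2-methylpropanoyloxy)pentan-2-yl]cyclohex-2-en-1-yl 2-methylpropanoate | C=C(I)[C@@H]1[C@H](O)CC(C)=C([C@@H](C)CCCOC(=O)C(C)C)[C@H]1OC(=O)C(C)C
F3 | step 10 | (4S,5Z)-4-(tert-butyldimethylsilyloxy)-5-[(2S)-5-(tert-butyldimethylsilyloxy)pentan-2-yl]-7-(1,3-dioxolan-2-yl)-6-methylhepta-1,2,5-triene | C1COC(O1)C/C(C)=C(/[C@@H](C)CCCO[Si](C)(C)C(C)(C)C)[C@@H](O[Si](C)(C)C(C)(C)C)C=C=C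
F4 | step 10 | (3Z,5S)-5-(tert-butyldimethylsilyloxy)-4-[(2S)-5-(tert-butyldimethylsilyloxy)pentan-2-yl]-3-methylocta-3,6,7-trienal | O=CC/C(C)=C(/[C@@H](C)CCCO[Si](C)(C)C(C)(C)C)[C@@H](O[Si](C)(C)C(C)(C)C)C=C=C
F5 | step 10 | (3aR,4S,7aR)-4-(tert-butyldimethylsilyloxy)-5-[(2S)-5-(tert-butyldimethylsilyloxy)pentan-2-yl]-6-methyl-3-methylidene-3a,4,7,7a-tetrahydro-1-benzofuran-2(3H)-one | C=C1C(=O)O[C@@H]2CC(C)=C([C@@H](C)CCCO[Si](C)(C)C(C)(C)C)[C@@H](O[Si](C)(C)C(C)(C)C)[C@H]12
F6 | step 10 | (3aS,4S,7aR)-4-hydroxy-5-[(2S)-5-hydroxypentan-2-yl]-6-methyl-3-methylidene-3a,4,7,7a-tetrahydro-1-benzofuran-2(3H)-one | C=C1C(=O)O[C@@H]2CC(C)=C([C@@H](C)CCCO)[C@@H](O)[C@H]12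
F7 | step 7 | (4Z)-6-(1,3-dioxolan-2-yl)-4-[(2S)-5-hydroxypentan-2-yl]-5-methyl-1-(trimethylsilyl)hex-4-en-1-yn-3-ol (C3 epimers) | C1COC(O1)C/C(C)=C(/[C@@H](C)CCCO)C(O)C#C[Si](C)(C)C
F8 | step 7 | (4Z)-6-(1,3-dioxolan-2-yl)-4-[(2S)-5-hydroxypentan-2-yl]-5-methyl-1-(trimethylsilyl)hex-4-en-1-yn-3-one | C1COC(O1)C/C(C)=C(/[C@@H](C)CCCO)C(=O)C#C[Si](C)(C)C
F9 | step 7 | (3R,4Z)-6-(1,3-dioxolan-2-yl)-4-[(2S)-5-hydroxypentan-2-yl]-5-methyl-1-(trimethylsilyl)hex-4-en-1-yn-3-ol | C1COC(O1)C/C(C)=C(/[C@@H](C)CCCO)[C@@H](O)C#C[Si](C)(C)C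
F10 | step 7 | (3S,4Z)-6-(1,3-dioxolan-2-yl)-4-[(2S)-5-hydroxypentan-2-yl]-5-methylhex-4-en-1-yn-3-ol | C1COC(O1)C/C(C)=C(/[C@@H](C)CCCO)[C@@H](O)C#C
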